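**Retrosynthetic overview**
- Ring A is a 2-acylresorcinol. The ring carbon bearing carbonyl carbon C-1 lies between the two C–OH carbons, and the other three ring carbons are unsubstituted CH. This is the pattern produced when the two carbons of a 1-methoxyalkyne are inserted into the C(=O)–CH= bond of unsubstituted cyclobut-2-en-1-one.
- Endgame: the target comes from its tetramethyl ether ketone (BBr3). That ketone comes from the benzylic carbinol (Dess–Martin oxidation), and the carbinol from its silyl ether. C-1 passes through the ring construction as a protected carbinol.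
- Key disconnection: ring A is split into cyclobut-2-en-1-one and the TBS ether of a 1-methoxyalkyn-3-ol, joined in the forward sense by a thermal vinylketene/alkyne benzannulation.
- The alkyne comes from 9-(3,4-dimethoxyphenyl)nonanal and lithium methoxyacetylide. The aldehyde comes from linear hydroformylation of the coupling product of an aryl Grignard reagent with 8-bromooct-1-ene. Cyclobutenone comes from 3-oxocyclobutane-1-carboxylic acid.
- Ring order: ring B (the catechol ring) is bought as its dimethyl ether. Ring A is the only ring formed, in step 7.

Key step: step 7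

Remark: the target has no stereocentre, so the carbinol carbon made in step 3 is carried as the racemate until step 10 turns it into carbonyl carbon C-1.

**Step 1**
Reactants: 1 4-bromo-1,2-dimethoxybenzene; 2 8-bromooct-1-ene
Product: 4 1,2-dimethoxy-4-(oct-7-en-1-yl)benzene, via 3,4-dimethoxyphenylmagnesium bromide 3 (not isolated)
Conditions: Mg, THF, reflux; then 2, Li2CuCl4 (3 mol %), NMP, THF, 0 °C → rt
Reagents that add atoms: none
Why: Copper-catalysed Kochi coupling of an aryl Grignard reagent with an unhindered primary alkyl bromide is a dependable sp2–sp3 bond formation, and the remote terminal alkene and the methyl ethers are inert to it.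

**Step 2**
Reactants: 4 1,2-dimethoxy-4-(oct-7-en-1-yl)benzene
Product: 5 9-(3,4-dimethoxyphenyl)nonanal
Conditions: Rh(acac)(CO)2 (0.5 mol %), Xantphos (2 mol %), CO/H2 (1:1, 10 bar), toluene, 80 °C
Reagents that add atoms: carbon monoxide, [C-]#[O+]
Why: Rhodium-catalysed hydroformylation with a wide-bite-angle diphosphine should place the formyl group on the terminal carbon of the 1-alkene, adding the one carbon that will become C-1.

**Step 3**
Reactants: 5 9-(3,4-dimethoxyphenyl)nonanal; 6 2-chloro-1,1-dimethoxyethane
Product: 8 racemic 11-(3,4-dimethoxyphenyl)-1-methoxyundec-1-yn-3-ol, via lithium methoxyacetylide 7 (not isolated)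
Conditions: Et2NH, n-BuLi, THF, 0 °C; 6 (one third of the amide), 0 °C; then 5, −78 °C → −20 °C; then H2O; chromatography on Et3N-deactivated silica
Reagents that add atoms: none
Why: Three equivalents of LiNEt2 remove methanol and then HCl from the chloroacetal (double β-elimination) and deprotonate the resulting methoxyethyne, and the acetylide then adds 1,2 to the aldehyde; the new carbinol centre forms without control as the racemate, which is harmless because it is oxidised later.

**Step 4**
Reactants: 8 racemic 11-(3,4-dimethoxyphenyl)-1-methoxyundec-1-yn-3-ol
Product: 9 racemic tert-butyl{[11-(3,4-dimethoxyphenyl)-1-methoxyundec-1-yn-3-yl]oxy}dimethylsilane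
Conditions: TBSCl, imidazole, DMF, rt
Reagents that add atoms: tert-butyldimethylsilyl chloride, CC(C)(C)[Si](C)(C)Cl
Why: Imidazole-promoted silylation of a secondary alcohol keeps the medium basic, so the acid-labile alkoxypropargylic alcohol never meets the conditions of a Meyer–Schuster rearrangement.

**Step 5**
Reactants: 10 3-oxocyclobutane-1-carboxylic acid
Product: 11 3-bromocyclobutan-1-one
Conditions: HgO, Br2, MgSO4, CH2Cl2, reflux
Reagents that add atoms: bromine, BrBr
Why: In the Cristol–Firth modification of the Hunsdiecker reaction the acyl hypobromite loses CO2 in a radical chain and the cyclobutyl radical abstracts bromine, while the ketone is left untouched.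

**Step 6**
Reactants: 11 3-bromocyclobutan-1-one
Product: 12 cyclobut-2-en-1-one
Conditions: n-Bu3N (2 equiv), neat, rt; vacuum transfer into a −78 °C trap; kept cold as a toluene solution and used at once
Reagents that add atoms: none
Why: A high-boiling, non-nucleophilic amine effects E1cB-type β-elimination of HBr from the β-bromoketone, and the volatile enone can be drawn away from base and salt before it polymerises.

**Step 7**
Reactants: 9 racemic tert-butyl{[11-(3,4-dimethoxyphenyl)-1-methoxyundec-1-yn-3-yl]oxy}dimethylsilane; 12 cyclobut-2-en-1-one
Product: 17 racemic 2-[1-(tert-butyldimethylsilyloxy)-9-(3,4-dimethoxyphenyl)nonyl]-3-methoxyphenol, via vinylketene 13 (not isolated), via 4-vinylcyclobutenone 14 (not isolated), via dienylketene 15 (not isolated), via cyclohexa-2,4-dienone 16 (not isolated)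
Conditions: 12 (2.5 equiv, toluene solution, syringe pump) added to 9, BHT (cat.), toluene (0.5 M), Ar, base-washed glassware, 80 °C; then 110 °C; then K2CO3, MeOH, rt
Reagents that add atoms: none
Why: Danheiser benzannulation, a four-stage pericyclic cascade: at 80 °C cyclobutenone 12 opens by a conrotatory 4π electrocyclic reaction to vinylketene 13, and the ketene C=C bond of 13 takes up the electron-rich triple bond of 9 in a [2+2] cycloaddition to give 4-vinylcyclobutenone 14, the event that makes both new skeletal bonds (ketene carbonyl carbon to the chain-bearing alkyne carbon, ketene α-carbon to the methoxy-bearing alkyne carbon). A second, reversible 4π opening turns 14 into dienylketene 15, ring A is then closed by a disrotatory 6π electrocyclisation that joins the ketene carbonyl carbon to the terminal vinyl carbon, and dienone 16 tautomerises irreversibly to phenol 17, which drains all the preceding equilibria. The closest known reactions are the thermal benzannulations of substituted cyclobutenones with 1-methoxyalkynes and siloxyalkynes, and a methyl ynol ether is chosen because it has no β-hydrogen and so cannot lose an alkene by a retro-ene reaction at these temperatures. The step needs regioselectivity in the cycloaddition, and the oxygen lone pair of the ynol ether secures it by making the chain-bearing carbon the nucleophilic terminus that attacks the electrophilic ketene carbonyl carbon, so that the carbinol carbon ends up between the hydroxyl and the methoxy group. It also needs capture of 13 to outrun self-reaction of the strained enone, which is why 12 is fed slowly into the hot concentrated solution of 9 and why a closing methanolysis frees any phenol that has been acylated by surplus ketene. No lasting stereocentre is created: the ring stereocentre of 14 disappears on opening, only the isomer of 15 with the vinyl group cis to the ketene carbon can cyclise while the other returns to 14, and the racemic silyloxy-bearing carbon is a spectator.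

**Step 8**
Reactants: 17 racemic 2-[1-(tert-butyldimethylsilyloxy)-9-(3,4-dimethoxyphenyl)nonyl]-3-methoxyphenol
Product: 18 racemic tert-butyl{[1-(2,6-dimethoxyphenyl)-9-(3,4-dimethoxyphenyl)nonyl]oxy}dimethylsilane
Conditions: MeI, K2CO3, DMF, rt
Reagents that add atoms: iodomethane, CI
Why: Williamson etherification caps the free phenol, so that the later hypervalent-iodine oxidant meets no electron-rich phenol and the freed benzylic alcohol cannot collapse to an ortho-quinone methide; the extra methyl group falls off with the others in the last step.

**Step 9**
Reactants: 18 racemic tert-butyl{[1-(2,6-dimethoxyphenyl)-9-(3,4-dimethoxyphenyl)nonyl]oxy}dimethylsilane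
Product: 19 racemic 1-(2,6-dimethoxyphenyl)-9-(3,4-dimethoxyphenyl)nonan-1-ol
Conditions: Bu4NF, THF, rt; then H2O
Reagents that add atoms: none
Why: Fluoride-induced desilylation is driven by the strong Si–F bond and touches neither the aryl methyl ethers nor the alkyl chain.

**Step 10**
Reactants: 19 racemic 1-(2,6-dimethoxyphenyl)-9-(3,4-dimethoxyphenyl)nonan-1-ol
Product: 20 1-(2,6-dimethoxyphenyl)-9-(3,4-dimethoxyphenyl)nonan-1-one
Conditions: Dess–Martin periodinane, CH2Cl2, 0 °C → rt
Reagents that add atoms: none
Why: Dess–Martin oxidation converts the hindered secondary benzylic alcohol into the aryl ketone under near-neutral conditions that spare the methoxyarenes, and it removes the only stereocentre.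

**Step 11**
Reactants: 20 1-(2,6-dimethoxyphenyl)-9-(3,4-dimethoxyphenyl)nonan-1-one
Product: 21 malabaricone C, 1-(2,6-dihydroxyphenyl)-9-(3,4-dihydroxyphenyl)nonan-1-one
Conditions: BBr3 (8 equiv), CH2Cl2, −78 °C → rt; then ice/H2O, work-up under Ar
Reagents that add atoms: none
Why: Lewis-acid ether cleavage with BBr3 removes all four aryl methyl groups by bromide attack on the boron-complexed O–CH3, with chelation to the ketone helping the two ortho ethers, and hydrolysis of the aryl borates should release the tetraphenol.

**Compound list**
1 | 4-bromo-1,2-dimethoxybenzene | COc1ccc(Br)cc1OC | starting material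
2 | 8-bromooct-1-ene | C=CCCCCCCBr | starting material
3 | 3,4-dimethoxyphenylmagnesium bromide | COc1ccc([Mg]Br)cc1OC | intermediate
4 | 1,2-dimethoxy-4-(oct-7-en-1-yl)benzene | C=CCCCCCCc1ccc(OC)c(OC)c1 | intermediate
5 | 9-(3,4-dimethoxyphenyl)nonanal | O=CCCCCCCCCc1ccc(OC)c(OC)c1 | intermediate
6 | 2-chloro-1,1-dimethoxyethane | COC(CCl)OC | starting material
7 | lithium methoxyacetylide | [Li]C#COC | intermediate
8 | racemic 11-(3,4-dimethoxyphenyl)-1-methoxyundec-1-yn-3-ol | COC#CC(O)CCCCCCCCc1ccc(OC)c(OC)c1 | intermediate
9 | racemic tert-butyl{[11-(3,4-dimethoxyphenyl)-1-methoxyundec-1-yn-3-yl]oxy}dimethylsilane | COC#CC(O[Si](C)(C)C(C)(C)C)CCCCCCCCc1ccc(OC)c(OC)c1 | intermediate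
10 | 3-oxocyclobutane-1-carboxylic acid | O=C1CC(C(=O)O)C1 | starting material
11 | 3-bromocyclobutan-1-one | O=C1CC(Br)C1 | intermediate
12 | cyclobut-2-en-1-one | O=C1C=CC1 | intermediate
13 | vinylketene (buta-1,3-dien-1-one) | C=CC=C=O | intermediate
14 | 2-[1-(tert-butyldimethylsilyloxy)-9-(3,4-dimethoxyphenyl)nonyl]-4-ethenyl-3-methoxycyclobut-2-en-1-one (mixture of diastereomers) | O=C1C(C(O[Si](C)(C)C(C)(C)C)CCCCCCCCc2ccc(OC)c(OC)c2)=C(OC)C1C=C | intermediate
15 | (3E)-2-[1-(tert-butyldimethylsilyloxy)-9-(3,4-dimethoxyphenyl)nonyl]-3-methoxyhexa-1,3,5-trien-1-one (vinyl group cis to the ketene carbon) | O=C=C(C(O[Si](C)(C)C(C)(C)C)CCCCCCCCc1ccc(OC)c(OC)c1)/C(OC)=C\C=C | intermediate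
16 | 2-[1-(tert-butyldimethylsilyloxy)-9-(3,4-dimethoxyphenyl)nonyl]-3-methoxycyclohexa-2,4-dien-1-one | O=C1CC=CC(OC)=C1C(O[Si](C)(C)C(C)(C)C)CCCCCCCCc2ccc(OC)c(OC)c2 | intermediate
17 | racemic 2-[1-(tert-butyldimethylsilyloxy)-9-(3,4-dimethoxyphenyl)nonyl]-3-methoxyphenol | COc1cccc(O)c1C(O[Si](C)(C)C(C)(C)C)CCCCCCCCc1ccc(OC)c(OC)c1 | intermediate
18 | racemic tert-butyl{[1-(2,6-dimethoxyphenyl)-9-(3,4-dimethoxyphenyl)nonyl]oxy}dimethylsilane | COc1cccc(OC)c1C(O[Si](C)(C)C(C)(C)C)CCCCCCCCc1ccc(OC)c(OC)c1 | intermediate
19 | racemic 1-(2,6-dimethoxyphenyl)-9-(3,4-dimethoxyphenyl)nonan-1-ol | COc1cccc(OC)c1C(O)CCCCCCCCc1ccc(OC)c(OC)c1 | intermediate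
20 | 1-(2,6-dimethoxyphenyl)-9-(3,4-dimethoxyphenyl)nonan-1-one | COc1cccc(OC)c1C(=O)CCCCCCCCc1ccc(OC)c(OC)c1 | intermediate
21 | malabaricone C | O=C(CCCCCCCCc1ccc(O)c(O)c1)c1c(O)cccc1O | target

**Total step count:** 11
**Longest linear sequence:** 9 steps (steps 1–4 and 7–11)

**Steps most likely to fail**

1. Step 7.
   - Oligomerisation of the strained enone and dimerisation of the ketene may outrun capture by an alkyne whose nucleophilic carbon is hindered and inductively deactivated by the silyloxy group.
   - Direct conjugate attack of the ynol ether on the enone is a further risk, as is thermal loss of silanol from the ortho-hydroxybenzylic ether.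
   - Fallback: ring A is attached ready-made by directed ortho-metalation. It sets out from aldehyde 5.
   - 1,3-Dimethoxybenzene is lithiated between its two methoxy groups (n-BuLi, THF, 0 °C → rt) to give 2,6-dimethoxyphenyllithium F1. This adds to 5 at −78 °C and, after aqueous quench, gives the carbinol directly.
   - The route is rejoined at 19 and finishes with steps 10 and 11.

2. Step 6.
   - Polymerisation and evaporative loss of the unsubstituted enone during vacuum transfer and storage may leave too little material of usable purity.
   - Fallback: vinylketene is made without any cyclobutenone, by photochemical Wolff rearrangement (the diazo ketone variant of the same benzannulation). It sets out from alkyne 9.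
   - 3-Bromopropanoyl chloride is added to excess diazomethane (Et2O, 0 °C) to give 4-bromo-1-diazobutan-2-one F2.
   - DBU (CH2Cl2, 0 °C) removes HBr to give 1-diazobut-3-en-2-one F3.
   - Irradiation of F3 together with 9 (low-pressure mercury lamp, 254 nm, CH2Cl2, rt) expels nitrogen and releases 13 at room temperature in the presence of the alkyne.
   - Subsequent heating in toluene at 80–110 °C carries 14, 15 and 16 forward, and the route is rejoined at 17.

3. Step 3.
   - Incomplete elimination of the chloroacetal would leave amide base, which can enolise the aldehyde and cause self-aldol condensation.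
   - Acid-triggered Meyer–Schuster rearrangement of the alkoxypropargylic alcohol during isolation is the second danger.
   - Fallback: an amine-free acetylide is made from a dichloroenol ether. It sets out from aldehyde 5.
   - Trichloroethene and KOMe (THF, rt, kept in solution throughout because dichloroethyne is passed through) give (E)-1,2-dichloro-1-methoxyethene F4.
   - The first equivalent of n-BuLi (THF, −78 → −40 °C) deprotonates F4 and expels LiCl to give 1-chloro-2-methoxyethyne F5.
   - The second equivalent exchanges the chlorine of F5 for lithium, so acetylide 7 is obtained with no amide or amine present.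
   - Aldehyde 5 is then added at −78 °C, and the route is rejoined at 8.

**Further compounds**
F1 | step 7 | 2,6-dimethoxyphenyllithium | [Li]c1c(OC)cccc1OC
F2 | step 6 | 4-bromo-1-diazobutan-2-one | [N-]=[N+]=CC(=O)CCBr
F3 | step 6 | 1-diazobut-3-en-2-one | C=CC(=O)C=[N+]=[N-]
F4 | step 3 | (E)-1,2-dichloro-1-methoxyethene | CO/C(Cl)=C\Cl
F5 | step 3 | 1-chloro-2-methoxyethyne | COC#CCl
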